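## Retrosynthetic overview

- The target is read as (1R,5R,6R)-6-aryl-3,7-dioxabicyclo[3.3.0]octan-2-one (C1, C2=O, O3, C4, C5, C6–Ar, O7, C8). Its syringyl O-4 carries an erythro (7′R,8′S)-guaiacylglycerol unit through C8′.
- Feature used: H1, H5 and H6 all lie on one face of the bicycle, and the C6 aryl group lies on the other (aryl endo, cis to the lactone ring). H5 and H1 can therefore be added last to the flat C1=C5 alkene of butenolide 14, from the face the aryl group leaves open.
- The tetrasubstituted C1=C5 unit is traced back to an allene. O7–C8 and C1–C2 are cut together (oxypalladation–methoxycarbonylation of α-allenol 9) and C2–O3 by lactonisation. Allenol 9 comes from syringaldehyde and but-2-yne-1,4-diol, with C6 set by oxazaborolidine reduction.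
- The aryl ether O–C8′ is made late. A Mitsunobu inversion joins phenol 16 to threo alcohol 27, which comes from vanillin by an Evans syn glycolate aldol.
- Ring order: dihydrofuran ring (step 7), lactone ring (step 8), saturation of the ring fusion (step 9). The dioxasilinane ring of the side chain is only a protecting group.

Key step: step 7

Assumption: in ketone 8 the electron-rich aryl ring lies in the carbonyl plane and is taken as the larger group towards the oxazaborolidine, so the (S)-catalyst should give (S)-9. The sense is to be checked on 9 by Mosher ester analysis, and the (R)-catalyst is used instead if the allenyl group proves the larger.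

## Route

Step 1
Reactants: 1 syringaldehyde
Product: 2 3,5-dimethoxy-4-(triisopropylsilyloxy)benzaldehyde
Conditions: TIPSCl, imidazole, DMF, rt → 40 °C
Reagents that add atoms: triisopropylsilyl chloride CC(C)[Si](Cl)(C(C)C)C(C)C
Why: Imidazole-promoted silylation of the phenol; the hindered aryl TIPS ether should survive aqueous indium, MnO2, borane, the carbonylation and acidic fluoride, yet fall to buffered fluoride in step 10.

Step 2
Reactants: 3 but-2-yne-1,4-diol
Product: 4 4-(tert-butyldimethylsilyloxy)but-2-yn-1-ol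
Conditions: TBSCl (1 equiv), 3 (3 equiv), imidazole, DMF, 0 °C → rt
Reagents that add atoms: tert-butyldimethylsilyl chloride CC(C)(C)[Si](C)(C)Cl
Why: Statistical monosilylation of a symmetrical diol used in excess; the unreacted diol is washed out with water.

Step 3
Reactants: 4 4-(tert-butyldimethylsilyloxy)but-2-yn-1-ol
Product: 5 1-bromo-4-(tert-butyldimethylsilyloxy)but-2-yne
Conditions: CBr4, PPh3, CH2Cl2, 0 °C
Reagents that add atoms: carbon tetrabromide BrC(Br)(Br)Br
Why: Appel bromination of a primary propargylic alcohol under neutral conditions, which leaves the silyl ether and the alkyne untouched.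

Step 4
Reactants: 2 3,5-dimethoxy-4-(triisopropylsilyloxy)benzaldehyde; 5 1-bromo-4-(tert-butyldimethylsilyloxy)but-2-yne
Product: 7 rac-1-(3,5-dimethoxy-4-triisopropylsilyloxyphenyl)-2-(tert-butyldimethylsilyloxymethyl)buta-2,3-dien-1-ol, via propargylindium dibromide 6 (not isolated)
Conditions: In powder, THF/sat. aq. NH4Cl, rt
Reagents that add atoms: none
Why: Indium Barbier reaction: with a γ-substituted propargyl bromide the metal sits on the unsubstituted CH2 terminus and the aldehyde is attacked by SE2′ through the alkyne carbon bearing CH2OTBS, giving the α-allenol rather than the homopropargyl alcohol, with C6 formed racemic at this stage.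

Step 5
Reactants: 7 rac-1-(3,5-dimethoxy-4-triisopropylsilyloxyphenyl)-2-(tert-butyldimethylsilyloxymethyl)buta-2,3-dien-1-ol
Product: 8 1-(3,5-dimethoxy-4-triisopropylsilyloxyphenyl)-2-(tert-butyldimethylsilyloxymethyl)buta-2,3-dien-1-one
Conditions: activated MnO2, CH2Cl2, rt
Reagents that add atoms: none
Why: MnO2 oxidation of a benzylic and allenylic alcohol under neutral conditions, which erases the racemic centre without isomerising the α-substituted allenyl ketone or touching the silyl ethers.

Step 6
Reactants: 8 1-(3,5-dimethoxy-4-triisopropylsilyloxyphenyl)-2-(tert-butyldimethylsilyloxymethyl)buta-2,3-dien-1-one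
Product: 9 (S)-1-(3,5-dimethoxy-4-triisopropylsilyloxyphenyl)-2-(tert-butyldimethylsilyloxymethyl)buta-2,3-dien-1-ol
Conditions: (S)-2-methyl-CBS-oxazaborolidine (0.3 equiv), catecholborane, EtNO2, −78 °C; MeOH quench
Reagents that add atoms: none
Why: Corey–Bakshi–Shibata reduction, a reaction type already used on allenyl ketones: the carbonyl oxygen binds the ring boron through the lone pair anti to the coplanar aryl group, the nitrogen-bound borane delivers hydride to the Re face and sets C6 as (S), and catecholborane at low temperature leaves the allene alone.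

Step 7
Reactants: 9 (S)-1-(3,5-dimethoxy-4-triisopropylsilyloxyphenyl)-2-(tert-butyldimethylsilyloxymethyl)buta-2,3-dien-1-ol
Product: 12 methyl (5S)-5-(3,5-dimethoxy-4-triisopropylsilyloxyphenyl)-4-(tert-butyldimethylsilyloxymethyl)-2,5-dihydrofuran-3-carboxylate, via dihydrofuranylpalladium trifluoroacetate 10 (not isolated), via acylpalladium trifluoroacetate 11 (not isolated)
Conditions: Pd(OCOCF3)2 (10 mol%), p-benzoquinone (1.5 equiv), CO (1 atm), MeOH, 0 °C → rt
Reagents that add atoms: carbon monoxide [C-]#[O+]; methanol CO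
Why: Proposed new method: divalent palladium binds the terminal C1=C8 π bond of the allene, the C6 hydroxyl adds anti to the metal at C8 (O7–C8 bond, 5-endo-trig closure of the 2,5-dihydrofuran ring) and leaves σ-vinylpalladium 10 at the former central carbon C1. CO then inserts to give acylpalladium 11 (C1–C2 bond), methanolysis releases ester 12 and zerovalent palladium, and p-benzoquinone with the two liberated protons restores divalent palladium. The closest known reaction types are the 5-endo oxypalladation of α-allenols with capture of the dihydrofuranylpalladium by allyl halides or alkenes, and the oxidative cyclisation–methoxycarbonylation of allenyl ketones to furan-3-carboxylates and of γ-allenols to tetrahydrofuranylacrylates; only the capture by CO and methanol after 5-endo closure of an α-allenol is new. No stereocentre is created: the C6–O bond is never broken and the terminal allene has no axial chirality, so C6 should keep its configuration. The C6 hydroxyl must cyclise rather than the C4 oxygen, which has the same 5-endo relationship to C8, and the TBS ether secures this. Oxypalladation must also win over chloropalladation, which with CuCl2 and CO is known to divert α-allenols to 3-(chloromethyl)butenolides, so catalyst and oxidant are chloride-free; the quinone takes up the acid as it forms, which disfavours protodepalladation and protects the TBS ether and the ionisable benzylic carbinol.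

Step 8
Reactants: 12 methyl (5S)-5-(3,5-dimethoxy-4-triisopropylsilyloxyphenyl)-4-(tert-butyldimethylsilyloxymethyl)-2,5-dihydrofuran-3-carboxylate
Product: 14 (6S)-6-(3,5-dimethoxy-4-triisopropylsilyloxyphenyl)-3,7-dioxabicyclo[3.3.0]oct-1(5)-en-2-one, via hydroxy ester 13 (not isolated)
Conditions: HF·pyridine, pyridine, THF, 0 °C → rt; then PPTS (cat.), toluene, 50 °C
Reagents that add atoms: none
Why: Acidic fluoride cleaves the primary alkyl TBS ether well before the hindered aryl TIPS ether, and the freed C4 hydroxyl, held cis to the ester across C1=C5, lactonises (C2–O3 bond) under mild acid catalysis; base is avoided because H6 is the vinylogously acidic γ-hydrogen of the enoate.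

Step 9
Reactants: 14 (6S)-6-(3,5-dimethoxy-4-triisopropylsilyloxyphenyl)-3,7-dioxabicyclo[3.3.0]oct-1(5)-en-2-one
Product: 15 (1R,5R,6R)-6-(3,5-dimethoxy-4-triisopropylsilyloxyphenyl)-3,7-dioxabicyclo[3.3.0]octan-2-one
Conditions: NiCl2·6H2O (0.2 equiv), NaBH4, MeOH/THF, −20 → 0 °C
Reagents that add atoms: none
Why: Nickel boride conjugate reduction of a butenolide: C5 of the nearly flat bicycle takes hydrogen on the face that carries H6 because the C6 aryl group shields the other; C1 is protonated at once by methanol on the same face since a trans-fused bicyclo[3.3.0]octane is too strained, so H1, H5 and H6 end up cis and the aryl endo (the change of the C6 descriptor from S to R is a priority change only).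

Step 10
Reactants: 15 (1R,5R,6R)-6-(3,5-dimethoxy-4-triisopropylsilyloxyphenyl)-3,7-dioxabicyclo[3.3.0]octan-2-one
Product: 16 (1R,5R,6R)-6-(4-hydroxy-3,5-dimethoxyphenyl)-3,7-dioxabicyclo[3.3.0]octan-2-one
Conditions: Bu4NF, AcOH, THF, 0 °C
Reagents that add atoms: none
Why: Fluoride cleavage of an aryl silyl ether; the acetic acid buffer keeps the phenol protonated, so neither lactone opening nor quinone methide-type epimerisation of the endo benzylic ether C6 should occur.

Step 11
Reactants: 17 vanillin
Product: 18 3-methoxy-4-(triisopropylsilyloxy)benzaldehyde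
Conditions: TIPSCl, imidazole, DMF, rt
Reagents that add atoms: triisopropylsilyl chloride CC(C)[Si](Cl)(C(C)C)C(C)C
Why: Standard phenol silylation; the TIPS ether should withstand the peroxide work-up of step 13, LiBH4 and hydrogenation, and leaves with fluoride in the last step.

Step 12
Reactants: 19 (S)-4-benzyloxazolidin-2-one; 20 benzyloxyacetyl chloride
Product: 22 (S)-4-benzyl-3-(benzyloxyacetyl)oxazolidin-2-one, via lithium oxazolidinide 21 (not isolated)
Conditions: n-BuLi, THF, −78 °C; then 20, −78 → 0 °C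
Reagents that add atoms: none
Why: N-acylation of the lithiated Evans auxiliary with an acid chloride, the standard entry to glycolate imides.

Step 13
Reactants: 22 (S)-4-benzyl-3-(benzyloxyacetyl)oxazolidin-2-one; 18 3-methoxy-4-(triisopropylsilyloxy)benzaldehyde
Product: 24 (S)-4-benzyl-3-[(2S,3R)-2-benzyloxy-3-hydroxy-3-(3-methoxy-4-triisopropylsilyloxyphenyl)propanoyl]oxazolidin-2-one, via Z-boron enolate 23 (not isolated)
Conditions: Bu2BOTf, Et3N, CH2Cl2, −78 → 0 °C; 18, −78 → 0 °C; then pH 7 buffer, MeOH, 30% H2O2, 0 °C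
Reagents that add atoms: none
Why: Evans syn glycolate aldol: the Z-boron enolate reacts through a closed chair transition state on the enolate face remote from the benzyl group of the (S)-auxiliary, which sets C8′ and C7′ together as the syn (threo) pair.

Step 14
Reactants: 24 (S)-4-benzyl-3-[(2S,3R)-2-benzyloxy-3-hydroxy-3-(3-methoxy-4-triisopropylsilyloxyphenyl)propanoyl]oxazolidin-2-one
Product: 25 (1R,2R)-2-benzyloxy-1-(3-methoxy-4-triisopropylsilyloxyphenyl)propane-1,3-diol
Conditions: LiBH4, MeOH (1 equiv), THF, 0 °C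
Reagents that add atoms: none
Why: Reductive removal of the auxiliary turns the imide carbonyl into C9′H2OH without touching either stereocentre (the C8′ descriptor changes from S to R by priority only).

Step 15
Reactants: 25 (1R,2R)-2-benzyloxy-1-(3-methoxy-4-triisopropylsilyloxyphenyl)propane-1,3-diol
Product: 26 (4R,5R)-5-benzyloxy-2,2-di-tert-butyl-4-(3-methoxy-4-triisopropylsilyloxyphenyl)-1,3,2-dioxasilinane
Conditions: tBu2Si(OTf)2, 2,6-lutidine, CH2Cl2, 0 °C
Reagents that add atoms: di-tert-butylsilyl bis(trifluoromethanesulfonate) CC(C)(C)[Si](OS(=O)(=O)C(F)(F)F)(OS(=O)(=O)C(F)(F)F)C(C)(C)C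
Why: Cyclic silylene protection of the 1,3-diol (O7′ and O9′) gives a fluoride-labile six-membered ring with the aryl group equatorial and O8′ axial.

Step 16
Reactants: 26 (4R,5R)-5-benzyloxy-2,2-di-tert-butyl-4-(3-methoxy-4-triisopropylsilyloxyphenyl)-1,3,2-dioxasilinane
Product: 27 (4R,5R)-2,2-di-tert-butyl-4-(3-methoxy-4-triisopropylsilyloxyphenyl)-1,3,2-dioxasilinan-5-ol
Conditions: H2 (1 atm), 10% Pd/C, EtOAc, rt
Reagents that add atoms: none
Why: Hydrogenolysis of the alkyl benzyl ether in a neutral solvent frees only O8′, since the silylated benzylic C7′–O bond and the aryl silyl ether are much slower to react.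

Step 17
Reactants: 16 (1R,5R,6R)-6-(4-hydroxy-3,5-dimethoxyphenyl)-3,7-dioxabicyclo[3.3.0]octan-2-one; 27 (4R,5R)-2,2-di-tert-butyl-4-(3-methoxy-4-triisopropylsilyloxyphenyl)-1,3,2-dioxasilinan-5-ol
Product: 28 (1R,5R,6R)-6-{4-[(4R,5S)-2,2-di-tert-butyl-4-(3-methoxy-4-triisopropylsilyloxyphenyl)-1,3,2-dioxasilinan-5-yloxy]-3,5-dimethoxyphenyl}-3,7-dioxabicyclo[3.3.0]octan-2-one
Conditions: PPh3, DIAD, toluene, 0 °C → rt
Reagents that add atoms: none
Why: Mitsunobu etherification: the activated axial C8′ oxygen is displaced by the phenol in an SN2 process with clean inversion, turning the threo alcohol into the erythro (7′R,8′S) ether as the trans-diequatorial ring product, while the ring holds the electron-rich aryl group gauche to the leaving group and so excludes aryl participation.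

Step 18
Reactants: 28 (1R,5R,6R)-6-{4-[(4R,5S)-2,2-di-tert-butyl-4-(3-methoxy-4-triisopropylsilyloxyphenyl)-1,3,2-dioxasilinan-5-yloxy]-3,5-dimethoxyphenyl}-3,7-dioxabicyclo[3.3.0]octan-2-one
Product: 29 CNP0398772.1
Conditions: Bu4NF (4 equiv), AcOH (4 equiv), THF, 0 °C → rt
Reagents that add atoms: none
Why: One buffered fluoride treatment removes the silylene and the aryl TIPS ether; the near-neutral medium spares the lactone, the acid-sensitive endo benzylic ether C6 and the p-hydroxybenzylic alcohol C7′.

## Compound list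

1 | syringaldehyde | COc1cc(C=O)cc(OC)c1O | starting material
2 | 3,5-dimethoxy-4-(triisopropylsilyloxy)benzaldehyde | COc1cc(C=O)cc(OC)c1O[Si](C(C)C)(C(C)C)C(C)C | intermediate
3 | but-2-yne-1,4-diol | OCC#CCO | starting material
4 | 4-(tert-butyldimethylsilyloxy)but-2-yn-1-ol | CC(C)(C)[Si](C)(C)OCC#CCO | intermediate
5 | 1-bromo-4-(tert-butyldimethylsilyloxy)but-2-yne | CC(C)(C)[Si](C)(C)OCC#CCBr | intermediate
6 | [4-(tert-butyldimethylsilyloxy)but-2-ynyl]indium dibromide (not isolated) | CC(C)(C)[Si](C)(C)OCC#CC[In](Br)Br | intermediate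
7 | rac-1-(3,5-dimethoxy-4-triisopropylsilyloxyphenyl)-2-(tert-butyldimethylsilyloxymethyl)buta-2,3-dien-1-ol | COc1cc(C(O)C(CO[Si](C)(C)C(C)(C)C)=C=C)cc(OC)c1O[Si](C(C)C)(C(C)C)C(C)C | intermediate
8 | 1-(3,5-dimethoxy-4-triisopropylsilyloxyphenyl)-2-(tert-butyldimethylsilyloxymethyl)buta-2,3-dien-1-one | COc1cc(C(=O)C(CO[Si](C)(C)C(C)(C)C)=C=C)cc(OC)c1O[Si](C(C)C)(C(C)C)C(C)C | intermediate
9 | (S)-1-(3,5-dimethoxy-4-triisopropylsilyloxyphenyl)-2-(tert-butyldimethylsilyloxymethyl)buta-2,3-dien-1-ol | COc1cc([C@H](O)C(CO[Si](C)(C)C(C)(C)C)=C=C)cc(OC)c1O[Si](C(C)C)(C(C)C)C(C)C | intermediate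
10 | 2,5-dihydrofuran-3-ylpalladium trifluoroacetate, Pd on C1 (not isolated) | COc1cc([C@@H]2OCC([Pd]OC(=O)C(F)(F)F)=C2CO[Si](C)(C)C(C)(C)C)cc(OC)c1O[Si](C(C)C)(C(C)C)C(C)C | intermediate
11 | 2,5-dihydrofuran-3-carbonylpalladium trifluoroacetate (not isolated) | COc1cc([C@@H]2OCC(C(=O)[Pd]OC(=O)C(F)(F)F)=C2CO[Si](C)(C)C(C)(C)C)cc(OC)c1O[Si](C(C)C)(C(C)C)C(C)C | intermediate
12 | methyl (5S)-5-(3,5-dimethoxy-4-triisopropylsilyloxyphenyl)-4-(tert-butyldimethylsilyloxymethyl)-2,5-dihydrofuran-3-carboxylate | COC(=O)C1=C(CO[Si](C)(C)C(C)(C)C)[C@H](c2cc(OC)c(O[Si](C(C)C)(C(C)C)C(C)C)c(OC)c2)OC1 | intermediate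
13 | methyl (5S)-5-(3,5-dimethoxy-4-triisopropylsilyloxyphenyl)-4-(hydroxymethyl)-2,5-dihydrofuran-3-carboxylate (not isolated) | COC(=O)C1=C(CO)[C@H](c2cc(OC)c(O[Si](C(C)C)(C(C)C)C(C)C)c(OC)c2)OC1 | intermediate
14 | (6S)-6-(3,5-dimethoxy-4-triisopropylsilyloxyphenyl)-3,7-dioxabicyclo[3.3.0]oct-1(5)-en-2-one | O=C1OCC2=C1CO[C@H]2c1cc(OC)c(O[Si](C(C)C)(C(C)C)C(C)C)c(OC)c1 | intermediate
15 | (1R,5R,6R)-6-(3,5-dimethoxy-4-triisopropylsilyloxyphenyl)-3,7-dioxabicyclo[3.3.0]octan-2-one | COc1cc([C@@H]2OC[C@@H]3C(=O)OC[C@@H]32)cc(OC)c1O[Si](C(C)C)(C(C)C)C(C)C | intermediate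
16 | (1R,5R,6R)-6-(4-hydroxy-3,5-dimethoxyphenyl)-3,7-dioxabicyclo[3.3.0]octan-2-one | COc1cc([C@@H]2OC[C@@H]3C(=O)OC[C@@H]32)cc(OC)c1O | intermediate
17 | vanillin | COc1cc(C=O)ccc1O | starting material
18 | 3-methoxy-4-(triisopropylsilyloxy)benzaldehyde | COc1cc(C=O)ccc1O[Si](C(C)C)(C(C)C)C(C)C | intermediate
19 | (S)-4-benzyloxazolidin-2-one | O=C1N[C@@H](Cc2ccccc2)CO1 | starting material
20 | benzyloxyacetyl chloride | O=C(Cl)COCc1ccccc1 | starting material
21 | lithium salt of (S)-4-benzyloxazolidin-2-one (not isolated) | [Li+].O=C1[N-][C@@H](Cc2ccccc2)CO1 | intermediate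
22 | (S)-4-benzyl-3-(benzyloxyacetyl)oxazolidin-2-one | O=C(COCc1ccccc1)N1[C@@H](Cc2ccccc2)COC1=O | intermediate
23 | Z-dibutylboron enolate of 22 (not isolated) | CCCCB(CCCC)O/C(=C\OCc1ccccc1)N1[C@@H](Cc2ccccc2)COC1=O | intermediate
24 | (S)-4-benzyl-3-[(2S,3R)-2-benzyloxy-3-hydroxy-3-(3-methoxy-4-triisopropylsilyloxyphenyl)propanoyl]oxazolidin-2-one | O=C([C@@H](OCc1ccccc1)[C@H](O)c1ccc(O[Si](C(C)C)(C(C)C)C(C)C)c(OC)c1)N1[C@@H](Cc2ccccc2)COC1=O | intermediate
25 | (1R,2R)-2-benzyloxy-1-(3-methoxy-4-triisopropylsilyloxyphenyl)propane-1,3-diol | OC[C@@H](OCc1ccccc1)[C@H](O)c1ccc(O[Si](C(C)C)(C(C)C)C(C)C)c(OC)c1 | intermediate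
26 | (4R,5R)-5-benzyloxy-2,2-di-tert-butyl-4-(3-methoxy-4-triisopropylsilyloxyphenyl)-1,3,2-dioxasilinane | CC(C)(C)[Si]1(C(C)(C)C)OC[C@@H](OCc2ccccc2)[C@@H](c2ccc(O[Si](C(C)C)(C(C)C)C(C)C)c(OC)c2)O1 | intermediate
27 | (4R,5R)-2,2-di-tert-butyl-4-(3-methoxy-4-triisopropylsilyloxyphenyl)-1,3,2-dioxasilinan-5-ol | CC(C)(C)[Si]1(C(C)(C)C)OC[C@@H](O)[C@@H](c2ccc(O[Si](C(C)C)(C(C)C)C(C)C)c(OC)c2)O1 | intermediate
28 | silylene- and TIPS-protected target, (1R,5R,6R) core with (4R,5S)-dioxasilinan-5-yl aryl ether | COc1cc([C@@H]2OC[C@@H]3C(=O)OC[C@@H]32)cc(OC)c1O[C@H]4CO[Si](C(C)(C)C)(C(C)(C)C)O[C@@H]4c5ccc(O[Si](C(C)C)(C(C)C)C(C)C)c(OC)c5 | intermediate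
29 | CNP0398772.1, (1R,5R,6R)-6-{4-[(1R,2S)-1,3-dihydroxy-1-(4-hydroxy-3-methoxyphenyl)propan-2-yloxy]-3,5-dimethoxyphenyl}-3,7-dioxabicyclo[3.3.0]octan-2-one | COc1cc([C@@H](O)[C@H](CO)Oc2c(OC)cc([C@@H]3OC[C@@H]4C(=O)OC[C@@H]43)cc2OC)ccc1O | target

## Step count

Total step count: 18.
Longest linear sequence: 11 steps (2, 3, 4, 5, 6, 7, 8, 9, 10, 17, 18, counted from but-2-yne-1,4-diol).

## Steps most likely to fail

**1. Step 7 (proposed new method).**
- Protodepalladation of the vinylpalladium may outrun CO insertion.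
- Methanol may attack the coordinated allene in place of the hydroxyl.
- Transient acid may cause solvolysis and loss of configuration at the benzylic carbinol.
- Fallback (known chemistry), setting out from 9: N-iodosuccinimide in CH2Cl2 at 0 °C performs the established 5-endo iodoetherification of α-allenols. It should give (2S)-2-(3,5-dimethoxy-4-triisopropylsilyloxyphenyl)-3-(tert-butyldimethylsilyloxymethyl)-4-iodo-2,5-dihydrofuran F1.
- The vinyl iodide is then methoxycarbonylated with the zerovalent palladium catalyst Pd(PPh3)4 (CO 1 atm, MeOH, Et3N, DMF, 60 °C). The route is rejoined at 12.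

**2. Step 6.**
- The ketone carries two flat sp2 substituents of similar size, so discrimination by the oxazaborolidine may be weak or of the opposite sense.
- Hydroboration or 1,4-reduction of the allenone may compete.
- Fallback, setting out from racemic 7 (step 5 is then not needed): acylation with (1S)-camphanic chloride (Et3N, DMAP, CH2Cl2) gives two diastereomeric esters, the (S)-carbinol camphanate F2 and the (R)-carbinol camphanate F3. They are separated by chromatography or crystallisation.
- Methanolysis of F2 (K2CO3, MeOH, 0 °C) returns to the route at 9.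

**3. Step 17.**
- Displacement at a secondary carbon flanked by two C–O bonds by a di-ortho-substituted phenol may be slow.
- Anti elimination of the axial activated oxygen with the axial H7′ or H9′ may then take over, as may alkylation of the reduced azodicarboxylate.
- Fallback, setting out from 27: activation and substitution are separated, as in carbohydrate chemistry. Tf2O and 2,6-lutidine in CH2Cl2 at −78 °C give (4R,5R)-2,2-di-tert-butyl-4-(3-methoxy-4-triisopropylsilyloxyphenyl)-1,3,2-dioxasilinan-5-yl trifluoromethanesulfonate F4.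
- The caesium phenoxide of 16 (Cs2CO3, MeCN, 0 °C → rt) displaces the smaller and far better leaving group with inversion. The route is rejoined at 28.

Further compounds
F1 | step 7 | (2S)-2-(3,5-dimethoxy-4-triisopropylsilyloxyphenyl)-3-(tert-butyldimethylsilyloxymethyl)-4-iodo-2,5-dihydrofuran | COc1cc([C@@H]2OCC(I)=C2CO[Si](C)(C)C(C)(C)C)cc(OC)c1O[Si](C(C)C)(C(C)C)C(C)C
F2 | step 6 | (1S,4R)-camphanate of (S)-allenol 9 | COc1cc([C@H](OC(=O)[C@@]23CC[C@@](C)(C(=O)O2)C3(C)C)C(CO[Si](C)(C)C(C)(C)C)=C=C)cc(OC)c1O[Si](C(C)C)(C(C)C)C(C)C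
F3 | step 6 | (1S,4R)-camphanate of the (R)-allenol | COc1cc([C@@H](OC(=O)[C@@]23CC[C@@](C)(C(=O)O2)C3(C)C)C(CO[Si](C)(C)C(C)(C)C)=C=C)cc(OC)c1O[Si](C(C)C)(C(C)C)C(C)C
F4 | step 17 | (4R,5R)-2,2-di-tert-butyl-4-(3-methoxy-4-triisopropylsilyloxyphenyl)-1,3,2-dioxasilinan-5-yl trifluoromethanesulfonate | CC(C)(C)[Si]1(C(C)(C)C)OC[C@@H](OS(=O)(=O)C(F)(F)F)[C@@H](c2ccc(O[Si](C(C)C)(C(C)C)C(C)C)c(OC)c2)O1
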